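**Assumption:** the target (2,5,6-tribromo-1-methylgramine N-oxide) has no stereocentre and no stereogenic double bond, so it is achiral and the structure as drawn is the single compound to be made.

## Retrosynthetic overview

1. The N-oxide 15 comes from the tertiary amine 13 by N-oxidation in the last step.
2. The C3–CH2N bond of 13 comes from an intermolecular Mannich reaction of 2,5,6-tribromo-1-methylindole 10 with Me2N=CH2+ I− 11 (the key C–C bond, joining the indole and the aminomethyl fragment).
3. The 2-bromoindole 10 comes from 5,6-dibromo-1-methyloxindole 8 by deoxygenative bromination with POBr3.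
4. 8 comes from 6-bromo-1-methyloxindole 6 (C5 bromination para to N), 6 from 6-bromo-1-methylisatin 3 (hydrazone, Wolff–Kishner), and 3 from 6-bromoisatin 1 and MeI.
5. No ring is built: the benzo-fused five-membered lactam is bought intact in 1 and becomes the pyrrole ring of the indole in step 5.

## Route

Step 1
Reactants: 1 6-bromoisatin (6-bromoindoline-2,3-dione); 2 iodomethane
Product: 3 6-bromo-1-methylindoline-2,3-dione
Conditions: MeI (1.3 eq), K2CO3 (1.5 eq), DMF, rt
Reagents that add atoms: iodomethane, CI
Why: SN2 N-alkylation of the acidic isatin N–H is clean because isatin has no C3–H that could compete, which is why the methyl group is put on before the oxindole stage.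

Step 2
Reactants: 3 6-bromo-1-methylindoline-2,3-dione; 4 hydrazine hydrate
Product: 5 (Z)-6-bromo-3-hydrazinylidene-1-methylindolin-2-one
Conditions: N2H4·H2O (2 eq), EtOH, reflux
Reagents that add atoms: hydrazine hydrate, NN.O
Why: Hydrazone formation (condensation) occurs only at the ketone-like C3 carbonyl, which is far more electrophilic than the C2 lactam carbonyl; the Z geometry (N–H···O=C2 hydrogen bond) is of no consequence because it disappears in step 3.

Step 3
Reactants: 5 (Z)-6-bromo-3-hydrazinylidene-1-methylindolin-2-one
Product: 6 6-bromo-1-methylindolin-2-one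
Conditions: NaOEt (2 eq), EtOH, reflux, N2; then aq HCl
Reagents that add atoms: none
Why: Wolff–Kishner reduction of an isatin 3-hydrazone proceeds under mild alkoxide conditions with loss of N2 and leaves the unactivated aryl bromide and the lactam untouched.

Step 4
Reactants: 6 6-bromo-1-methylindolin-2-one; 7 N-bromosuccinimide
Product: 8 5,6-dibromo-1-methylindolin-2-one
Conditions: NBS (1.0 eq), MeCN, 0 °C to rt, dark
Reagents that add atoms: N-bromosuccinimide, O=C1CCC(=O)N1Br
Why: Electrophilic aromatic bromination of an N-alkyloxindole goes para to the amide nitrogen (C5), since C7 is flanked by N-methyl and bromine and one equivalent of NBS in MeCN spares the C3 methylene.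

Step 5
Reactants: 8 5,6-dibromo-1-methylindolin-2-one; 9 phosphorus oxybromide
Product: 10 2,5,6-tribromo-1-methyl-1H-indole
Conditions: POBr3 (1.5 eq), ClCH2CH2Cl, 80 °C; ice-water quench
Reagents that add atoms: phosphorus oxybromide, O=P(Br)(Br)Br
Why: Deoxygenative bromination of a lactam (O-phosphorylation, bromide addition–elimination, then tautomerisation to the aromatic indole) places bromine at C2, which direct electrophilic bromination of an indole cannot reach.

Step 6
Reactants: 10 2,5,6-tribromo-1-methyl-1H-indole; 11 Eschenmoser's salt (N,N-dimethylmethyleneiminium iodide, Me2N=CH2+ I−)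
Product: 13 2,5,6-tribromo-1-methylgramine, via 2,5,6-tribromo-1-methylgramine hydroiodide 12 (not isolated)
Conditions: Me2N=CH2+ I− (1.5 eq), MeCN, rt to 50 °C; aq NaOH work-up
Reagents that add atoms: Eschenmoser's salt, C=[N+](C)C.[I-]
Why: Intermolecular Mannich reaction: the preformed iminium ion attacks C3, the only free nucleophilic position of the N-methylindole, under acid-free conditions that the 2-bromoindole tolerates, and base releases the free amine from its hydroiodide.

Step 7
Reactants: 13 2,5,6-tribromo-1-methylgramine; 14 3-chloroperoxybenzoic acid (mCPBA)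
Product: 15 2,5,6-tribromo-1-methylgramine N-oxide (target)
Conditions: mCPBA (1.05 eq), CH2Cl2, 0 °C; filtration through basic alumina (CH2Cl2/MeOH)
Reagents that add atoms: mCPBA, OOC(=O)c1cccc(Cl)c1
Why: N-oxidation of the trialkylamine by the peracid is much faster than attack on the tetrasubstituted indole C2=C3 bond, which is deactivated by three bromines, and no stereocentre is created.

## Compound list

1 | 6-bromoisatin (6-bromoindoline-2,3-dione) | O=C1Nc2cc(Br)ccc2C1=O | starting material
2 | iodomethane | CI | starting material
3 | 6-bromo-1-methylindoline-2,3-dione | CN1C(=O)C(=O)c2ccc(Br)cc21 | intermediate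
4 | hydrazine hydrate | NN.O | starting material
5 | (Z)-6-bromo-3-hydrazinylidene-1-methylindolin-2-one | CN1C(=O)/C(=N\N)c2ccc(Br)cc21 | intermediate
6 | 6-bromo-1-methylindolin-2-one | CN1C(=O)Cc2ccc(Br)cc21 | intermediate
7 | N-bromosuccinimide | O=C1CCC(=O)N1Br | starting material
8 | 5,6-dibromo-1-methylindolin-2-one | CN1C(=O)Cc2cc(Br)c(Br)cc21 | intermediate
9 | phosphorus oxybromide (POBr3) | O=P(Br)(Br)Br | starting material
10 | 2,5,6-tribromo-1-methyl-1H-indole | Cn1c(Br)cc2cc(Br)c(Br)cc21 | intermediate
11 | Eschenmoser's salt (N,N-dimethylmethyleneiminium iodide) | C=[N+](C)C.[I-] | starting material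
12 | 2,5,6-tribromo-1-methylgramine hydroiodide | Cn1c(Br)c(C[NH+](C)C)c2cc(Br)c(Br)cc21.[I-] | intermediate (not isolated)
13 | 2,5,6-tribromo-1-methylgramine [1-(2,5,6-tribromo-1-methyl-1H-indol-3-yl)-N,N-dimethylmethanamine] | Cn1c(Br)c(CN(C)C)c2cc(Br)c(Br)cc21 | intermediate
14 | 3-chloroperoxybenzoic acid (mCPBA) | OOC(=O)c1cccc(Cl)c1 | starting material
15 | 2,5,6-tribromo-1-methylgramine N-oxide [1-(2,5,6-tribromo-1-methyl-1H-indol-3-yl)-N,N-dimethylmethanamine N-oxide] | Cn1c(Br)c(C[N+](C)(C)[O-])c2cc(Br)c(Br)cc21 | target

## Summary

Total step count: 7. Longest linear sequence: 7 steps (from 1).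

## Steps most likely to fail, with fallbacks

**Step 5 (oxindole to 2-bromoindole).** The yield can be moderate and 10 is sensitive to acid and light. The fallback sets out from 8 and comes back at 13, so that free 10 is never handled. 8 is condensed with N,N-dimethylformamide dimethyl acetal in toluene at 100 °C, a Mannich-type aminomethylenation of the lactam enol. This gives 5,6-dibromo-3-[(dimethylamino)methylidene]-1-methylindolin-2-one F3 as an E/Z mixture of no consequence. POBr3 in CH2Cl2 (0 °C to rt) activates the much more nucleophilic oxygen of this vinylogous amide and gives N-[(2,5,6-tribromo-1-methyl-1H-indol-3-yl)methylidene]-N-methylmethanaminium bromide F4. F4 is not isolated; NaBH4 in MeOH at 0 °C reduces it in the same flask to 13.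

**Step 6 (Mannich reaction on the deactivated, 2-substituted indole 10).** C3 may be too poor a nucleophile. The fallback sets out from 8 and comes back at 13, running the Mannich reaction before the 2-bromine is in place. 8 is reduced with i-Bu2AlH (CH2Cl2, −78 to 0 °C), and the 2-hydroxyindoline dehydrates on acidic work-up to 5,6-dibromo-1-methyl-1H-indole F5. The Mannich reaction of this more nucleophilic indole with 11 in MeCN at rt gives 5,6-dibromo-1-methylgramine F6. NBS (1.0 eq) in AcOH/TFA at 0–10 °C then brominates C2 of the protonated amine and gives 13; protonation suppresses retro-Mannich loss of the side chain.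

**Step 4 (regioselective C5 bromination of the oxindole).** Some C7 or C3 bromination is possible. The fallback sets out from 3 and comes back at 8, moving the bromination to the isatin stage, where there is no enolisable C3–H. 3 is treated with NBS in concentrated H2SO4 at rt to give 5,6-dibromo-1-methylindoline-2,3-dione F1 (C5, para to N). Hydrazine hydrate in refluxing EtOH gives (Z)-5,6-dibromo-3-hydrazinylidene-1-methylindolin-2-one F2. NaOEt in refluxing EtOH (Wolff–Kishner) then gives 8.

## Further compounds

F1 | step 4 | 5,6-dibromo-1-methylindoline-2,3-dione | CN1C(=O)C(=O)c2cc(Br)c(Br)cc21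
F2 | step 4 | (Z)-5,6-dibromo-3-hydrazinylidene-1-methylindolin-2-one | CN1C(=O)/C(=N\N)c2cc(Br)c(Br)cc21
F3 | step 5 | 5,6-dibromo-3-[(dimethylamino)methylidene]-1-methylindolin-2-one (E/Z mixture) | CN1C(=O)C(=CN(C)C)c2cc(Br)c(Br)cc21
F4 | step 5 | N-[(2,5,6-tribromo-1-methyl-1H-indol-3-yl)methylidene]-N-methylmethanaminium bromide | Cn1c(Br)c(C=[N+](C)C)c2cc(Br)c(Br)cc21.[Br-]
F5 | step 6 | 5,6-dibromo-1-methyl-1H-indole | Cn1ccc2cc(Br)c(Br)cc21
F6 | step 6 | 5,6-dibromo-1-methylgramine | Cn1cc(CN(C)C)c2cc(Br)c(Br)cc21
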